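**Retrosynthetic overview**
1. The last skeletal bond is CH2–C5' of the resorcinol ring: Friedel–Crafts benzylation of 3-arylcoumarin triol 21 by benzofuran-3-ylmethanol 12, then removal of the MOM groups.
2. The plan rests on the ring A C2 hydroxyl lying ortho to the ring A C1–benzofuran C2 bond while benzofuran C3 carries exactly one carbon. Tying that oxygen to that carbon as a lactone makes the benzofuran half the coumestan 10, which hydride reopens to the phenol and the carbinol.
3. The furan ring of 10 is closed at carbon (benzofuran C3–C3a) by palladium-catalysed intramolecular direct arylation of the 4-(2-bromoaryloxy)coumarin 9. The pyranone ring is made first (acetophenone 4 plus diethyl carbonate) and the ether by tosylate displacement with bromophenol 8.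
4. Both 1,1-dimethylallyl groups come from aryl bromides and prenylboronate 3 by γ-selective Suzuki–Miyaura coupling. The coumarin ring of 21 is closed by esterification/Knoevenagel condensation of aldehyde 14 with acid 17.
5. Ring order: pyranone of 5, furan of 10 (key), lactone reopened; coumarin of 19 built separately; union last.

Key step: step 7

Remark on the chemistry: the target has no stereocentre and no stereogenic double bond, so no stereocontrol is needed. MOM = methoxymethyl. 2,4-Dihydroxyphenylacetic acid is assumed to be a purchasable building block.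

**Route**

Step 1
Reactants: 1 1-(5-bromo-2,4-dihydroxyphenyl)ethanone
Product: 2 1-[5-bromo-2-hydroxy-4-(methoxymethoxy)phenyl]ethanone
Conditions: MOMCl (1.1 equiv), K2CO3 (1.5 equiv), acetone, 0 °C to rt
Reagents that add atoms: chloromethyl methyl ether (MOMCl), COCCl
Why: Williamson-type MOM protection, selective because the 2-OH is locked in a hydrogen bond to the acetyl carbonyl while the 4-OH, acidified by the ortho bromine, is alkylated.

Step 2
Reactants: 2 1-[5-bromo-2-hydroxy-4-(methoxymethoxy)phenyl]ethanone; 3 prenylboronic acid pinacol ester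
Product: 4 1-[2-hydroxy-4-(methoxymethoxy)-5-(2-methylbut-3-en-2-yl)phenyl]ethanone
Conditions: 3 (1.5 equiv), Pd(OAc)2 (2 mol%), electron-poor biaryl phosphine of the JackiePhos type, P[3,5-(CF3)2C6H3]2 (4 mol%), K3PO4 (aq, 3 equiv), THF, 40 °C
Reagents that add atoms: none
Why: γ-selective Suzuki–Miyaura allylation, in which SE2' transmetalation of the prenylboronate puts palladium on the tertiary carbon and the electron-poor ligand makes reductive elimination faster than σ–π–σ isomerisation, so the branched 1,1-dimethylallyl arene should form; the chelated phenol and the ketone tolerate aqueous phosphate.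

Step 3
Reactants: 4 1-[2-hydroxy-4-(methoxymethoxy)-5-(2-methylbut-3-en-2-yl)phenyl]ethanone
Product: 5 4-hydroxy-7-(methoxymethoxy)-6-(2-methylbut-3-en-2-yl)-2H-chromen-2-one
Conditions: NaH (4 equiv), (EtO)2CO (5 equiv), toluene, 100 °C; then cold 1 M HCl to pH 3
Reagents that add atoms: diethyl carbonate, CCOC(=O)OCC
Why: Claisen-type acylation of the ketone enolate by diethyl carbonate followed by lactonisation onto the free 2-OH is the standard 4-hydroxycoumarin synthesis from 2-hydroxyacetophenones, and the MOM ether and the alkene are inert to NaH.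

Step 4
Reactants: 5 4-hydroxy-7-(methoxymethoxy)-6-(2-methylbut-3-en-2-yl)-2H-chromen-2-one
Product: 6 7-(methoxymethoxy)-6-(2-methylbut-3-en-2-yl)-2-oxo-2H-chromen-4-yl 4-methylbenzenesulfonate
Conditions: TsCl (1.2 equiv), Et3N (1.5 equiv), CH2Cl2, 0 °C to rt
Reagents that add atoms: p-toluenesulfonyl chloride, Cc1ccc(cc1)S(=O)(=O)Cl
Why: O-sulfonylation of the acidic vinylogous-acid hydroxyl gives a vinylogous acyl tosylate activated for addition–elimination at C4.

Step 5
Reactants: 7 4-bromoresorcinol
Product: 8 2-bromo-5-(methoxymethoxy)phenol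
Conditions: NaH (2.1 equiv), THF/DMF, 0 °C; MOMCl (1.0 equiv), −20 to 0 °C; aq NH4Cl
Reagents that add atoms: chloromethyl methyl ether (MOMCl), COCCl
Why: Williamson monoalkylation of the resorcinol dianion should occur at the more basic and less hindered phenoxide para to bromine, leaving free the hydroxyl that is flanked by the bromide.

Step 6
Reactants: 6 7-(methoxymethoxy)-6-(2-methylbut-3-en-2-yl)-2-oxo-2H-chromen-4-yl 4-methylbenzenesulfonate; 8 2-bromo-5-(methoxymethoxy)phenol
Product: 9 4-[2-bromo-5-(methoxymethoxy)phenoxy]-7-(methoxymethoxy)-6-(2-methylbut-3-en-2-yl)-2H-chromen-2-one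
Conditions: K2CO3 (1.5 equiv), DMF, 60 °C
Reagents that add atoms: none
Why: Addition–elimination (vinylogous acyl substitution) of the phenoxide at coumarin C4 with loss of tosylate is the usual entry to 4-aryloxycoumarins.

Step 7
Reactants: 9 4-[2-bromo-5-(methoxymethoxy)phenoxy]-7-(methoxymethoxy)-6-(2-methylbut-3-en-2-yl)-2H-chromen-2-one
Product: 10 3,9-bis(methoxymethoxy)-2-(2-methylbut-3-en-2-yl)-6H-benzofuro[3,2-c]chromen-6-one (the coumestan)
Conditions: Pd(OAc)2 (5 mol%), PCy3·HBF4 (10 mol%), PivOH (30 mol%), K2CO3 (2 equiv), DMA, 110 °C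
Reagents that add atoms: none
Why: Zerovalent palladium inserts into the aryl C–Br bond next to the ether oxygen, pivalate-assisted concerted metalation–deprotonation at coumarin C3–H (the nucleophilic α-carbon of the 4-aryloxy enoate) gives a six-membered oxa-palladacycle, and C–C reductive elimination forms the C6a–C6b bond (benzofuran C3–C3a). The closest known reaction type is the palladium-catalysed intramolecular direct arylation of 4-(2-halophenoxy)coumarins to coumestans. The furan ring is closed at carbon by ring contraction of the palladacycle to the five-membered ring, the ether oxygen being already in place. No stereocentre is formed. The step needs site selectivity on the arene and chemoselectivity over the vinyl group: the bromine fixes the coupling carbon para to the MOM ether so only the 9-oxygenated coumestan can form, and the intramolecular closure should outrun intermolecular Heck insertion into the hindered neopentyl-type vinyl group, while the MOM ethers and the lactone are stable to carbonate in DMA.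

Step 8
Reactants: 10 3,9-bis(methoxymethoxy)-2-(2-methylbut-3-en-2-yl)-6H-benzofuro[3,2-c]chromen-6-one
Product: 11 {2-[2-hydroxy-4-(methoxymethoxy)-5-(2-methylbut-3-en-2-yl)phenyl]-6-(methoxymethoxy)-1-benzofuran-3-yl}methanol
Conditions: LiAlH4 (2 equiv), THF, 0 °C; aq potassium sodium tartrate work-up
Reagents that add atoms: none
Why: Lactone reduction by LiAlH4 turns the lactone carbon into the primary carbinol and releases the ring A phenol, the known opening of coumestans to 2-(2-hydroxyaryl)-3-(hydroxymethyl)benzofurans, with MOM ethers and the vinyl group inert to hydride.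

Step 9
Reactants: 11 {2-[2-hydroxy-4-(methoxymethoxy)-5-(2-methylbut-3-en-2-yl)phenyl]-6-(methoxymethoxy)-1-benzofuran-3-yl}methanol
Product: 12 {2-[2,4-bis(methoxymethoxy)-5-(2-methylbut-3-en-2-yl)phenyl]-6-(methoxymethoxy)-1-benzofuran-3-yl}methanol
Conditions: MOMCl (1.1 equiv), K2CO3, acetone, 0 °C to rt
Reagents that add atoms: chloromethyl methyl ether (MOMCl), COCCl
Why: Carbonate deprotonates only the phenol, so Williamson alkylation caps the ring A 2-OH and leaves the primary alcohol free, which prevents acid-induced closure of this phenol onto the benzylic carbon (pterocarpene formation) in step 15.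

Step 10
Reactants: 13 5-bromo-2,4-dihydroxybenzaldehyde
Product: 14 5-bromo-2-hydroxy-4-(methoxymethoxy)benzaldehyde
Conditions: MOMCl (1.05 equiv), K2CO3, acetone, 0 °C to rt
Reagents that add atoms: chloromethyl methyl ether (MOMCl), COCCl
Why: Williamson-type MOM protection, selective for the 4-OH because the 2-OH is hydrogen-bonded to the formyl group.

Step 11
Reactants: 15 2,4-dihydroxyphenylacetic acid
Product: 17 2-[2,4-bis(methoxymethoxy)phenyl]acetic acid, via methoxymethyl ester 16 (not isolated)
Conditions: MOMCl (3.5 equiv), iPr2NEt (4 equiv), CH2Cl2, 0 °C to rt; then LiOH, THF/MeOH/H2O, rt; cold 1 M HCl to pH 4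
Reagents that add atoms: chloromethyl methyl ether (MOMCl), COCCl; lithium hydroxide, [Li+].[OH-]
Why: Exhaustive MOM alkylation of the carboxylate and both phenols followed by saponification of the labile MOM ester gives the acid with both phenols masked, which blocks lactonisation to the benzofuranone.

Step 12
Reactants: 14 5-bromo-2-hydroxy-4-(methoxymethoxy)benzaldehyde; 17 2-[2,4-bis(methoxymethoxy)phenyl]acetic acid
Product: 19 6-bromo-3-[2,4-bis(methoxymethoxy)phenyl]-7-(methoxymethoxy)-2H-chromen-2-one, via aryl ester 18 (not isolated)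
Conditions: DCC (1.1 equiv), DMAP (10 mol%), CH2Cl2, 0 °C to rt; then DBU (0.3 equiv), rt
Reagents that add atoms: none
Why: Steglich esterification of the salicylaldehyde phenol followed by base-catalysed intramolecular Knoevenagel condensation (aldol addition of the arylacetate enolate to the formyl group, then dehydration) closes the pyranone, the pathway that underlies Perkin-type 3-arylcoumarin syntheses.

Step 13
Reactants: 19 6-bromo-3-[2,4-bis(methoxymethoxy)phenyl]-7-(methoxymethoxy)-2H-chromen-2-one; 3 prenylboronic acid pinacol ester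
Product: 20 3-[2,4-bis(methoxymethoxy)phenyl]-7-(methoxymethoxy)-6-(2-methylbut-3-en-2-yl)-2H-chromen-2-one
Conditions: 3 (1.5 equiv), Pd(OAc)2 (2 mol%), electron-poor biaryl phosphine of the JackiePhos type (4 mol%), K3PO4 (aq, 3 equiv), THF, 40 °C
Reagents that add atoms: none
Why: The same γ-selective Suzuki–Miyaura allylation as in step 2, placed after coumarin formation so that no aldehyde is exposed to the allylboronate (no competing allylboration).

Step 14
Reactants: 20 3-[2,4-bis(methoxymethoxy)phenyl]-7-(methoxymethoxy)-6-(2-methylbut-3-en-2-yl)-2H-chromen-2-one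
Product: 21 3-(2,4-dihydroxyphenyl)-7-hydroxy-6-(2-methylbut-3-en-2-yl)-2H-chromen-2-one
Conditions: 3 M HCl (aq), MeOH/THF, 40 °C
Reagents that add atoms: none
Why: Acid-catalysed acetal exchange with methanol removes the three MOM groups, while the monosubstituted vinyl group of the reverse prenyl unit is protonated only slowly under these mild conditions.

Step 15
Reactants: 12 {2-[2,4-bis(methoxymethoxy)-5-(2-methylbut-3-en-2-yl)phenyl]-6-(methoxymethoxy)-1-benzofuran-3-yl}methanol; 21 3-(2,4-dihydroxyphenyl)-7-hydroxy-6-(2-methylbut-3-en-2-yl)-2H-chromen-2-one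
Product: 22 3-[5-({2-[2,4-bis(methoxymethoxy)-5-(2-methylbut-3-en-2-yl)phenyl]-6-(methoxymethoxy)-1-benzofuran-3-yl}methyl)-2,4-dihydroxyphenyl]-7-hydroxy-6-(2-methylbut-3-en-2-yl)-2H-chromen-2-one
Conditions: Sc(OTf)3 (5 mol%), MeCN, 0 °C to rt; 21 (3 equiv), slow addition of 12
Reagents that add atoms: none
Why: Friedel–Crafts benzylation, in which Sc(OTf)3 ionises the carbinol to a cation stabilised by the furan oxygen and the 2-aryl group, and the free resorcinol ring of 21 should attack at C5' (para to the 2'-OH, ortho to the 4'-OH), which is less hindered than C3' between the two hydroxyls and more nucleophilic than the lactone-deactivated coumarin C8; excess 21 and slow addition should suppress self-alkylation of 12.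

Step 16
Reactants: 22 the tris-MOM ether of the target (structure as in step 15)
Product: 23 3-[5-({2-[2,4-dihydroxy-5-(2-methylbut-3-en-2-yl)phenyl]-6-hydroxy-1-benzofuran-3-yl}methyl)-2,4-dihydroxyphenyl]-7-hydroxy-6-(2-methylbut-3-en-2-yl)-2H-chromen-2-one (target)
Conditions: 3 M HCl (aq), MeOH/THF, 40 °C
Reagents that add atoms: none
Why: Acid-catalysed MOM removal by acetal exchange with methanol should free the three remaining phenols, and the diarylmethane bridge cannot ionise under these conditions.

**Compound list**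
1 | 1-(5-bromo-2,4-dihydroxyphenyl)ethanone | CC(=O)c1cc(Br)c(O)cc1O | starting material
2 | 1-[5-bromo-2-hydroxy-4-(methoxymethoxy)phenyl]ethanone | CC(=O)c1cc(Br)c(OCOC)cc1O | intermediate
3 | prenylboronic acid pinacol ester | CC(C)=CCB1OC(C)(C)C(C)(C)O1 | starting material
4 | 1-[2-hydroxy-4-(methoxymethoxy)-5-(2-methylbut-3-en-2-yl)phenyl]ethanone | CC(=O)c1cc(C(C)(C)C=C)c(OCOC)cc1O | intermediate
5 | 4-hydroxy-7-(methoxymethoxy)-6-(2-methylbut-3-en-2-yl)-2H-chromen-2-one | C=CC(C)(C)c1cc2c(O)cc(=O)oc2cc1OCOC | intermediate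
6 | 7-(methoxymethoxy)-6-(2-methylbut-3-en-2-yl)-2-oxo-2H-chromen-4-yl 4-methylbenzenesulfonate | C=CC(C)(C)c1cc2c(OS(=O)(=O)c3ccc(C)cc3)cc(=O)oc2cc1OCOC | intermediate
7 | 4-bromoresorcinol | Oc1ccc(Br)c(O)c1 | starting material
8 | 2-bromo-5-(methoxymethoxy)phenol | Oc1cc(OCOC)ccc1Br | intermediate
9 | 4-[2-bromo-5-(methoxymethoxy)phenoxy]-7-(methoxymethoxy)-6-(2-methylbut-3-en-2-yl)-2H-chromen-2-one | C=CC(C)(C)c1cc2c(Oc3cc(OCOC)ccc3Br)cc(=O)oc2cc1OCOC | intermediate
10 | 3,9-bis(methoxymethoxy)-2-(2-methylbut-3-en-2-yl)-6H-benzofuro[3,2-c]chromen-6-one | C=CC(C)(C)c1cc2c(cc1OCOC)oc(=O)c1c2oc2cc(OCOC)ccc12 | intermediate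
11 | {2-[2-hydroxy-4-(methoxymethoxy)-5-(2-methylbut-3-en-2-yl)phenyl]-6-(methoxymethoxy)-1-benzofuran-3-yl}methanol | C=CC(C)(C)c1cc(-c2oc3cc(OCOC)ccc3c2CO)c(O)cc1OCOC | intermediate
12 | {2-[2,4-bis(methoxymethoxy)-5-(2-methylbut-3-en-2-yl)phenyl]-6-(methoxymethoxy)-1-benzofuran-3-yl}methanol | C=CC(C)(C)c1cc(-c2oc3cc(OCOC)ccc3c2CO)c(OCOC)cc1OCOC | intermediate
13 | 5-bromo-2,4-dihydroxybenzaldehyde | O=Cc1cc(Br)c(O)cc1O | starting material
14 | 5-bromo-2-hydroxy-4-(methoxymethoxy)benzaldehyde | O=Cc1cc(Br)c(OCOC)cc1O | intermediate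
15 | 2,4-dihydroxyphenylacetic acid | OC(=O)Cc1ccc(O)cc1O | starting material
16 | methoxymethyl 2-[2,4-bis(methoxymethoxy)phenyl]acetate | COCOC(=O)Cc1ccc(OCOC)cc1OCOC | intermediate
17 | 2-[2,4-bis(methoxymethoxy)phenyl]acetic acid | OC(=O)Cc1ccc(OCOC)cc1OCOC | intermediate
18 | 4-bromo-2-formyl-5-(methoxymethoxy)phenyl 2-[2,4-bis(methoxymethoxy)phenyl]acetate | O=Cc1cc(Br)c(OCOC)cc1OC(=O)Cc1ccc(OCOC)cc1OCOC | intermediate
19 | 6-bromo-3-[2,4-bis(methoxymethoxy)phenyl]-7-(methoxymethoxy)-2H-chromen-2-one | COCOc1ccc(-c2cc3cc(Br)c(OCOC)cc3oc2=O)c(OCOC)c1 | intermediate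
20 | 3-[2,4-bis(methoxymethoxy)phenyl]-7-(methoxymethoxy)-6-(2-methylbut-3-en-2-yl)-2H-chromen-2-one | C=CC(C)(C)c1cc2cc(-c3ccc(OCOC)cc3OCOC)c(=O)oc2cc1OCOC | intermediate
21 | 3-(2,4-dihydroxyphenyl)-7-hydroxy-6-(2-methylbut-3-en-2-yl)-2H-chromen-2-one | C=CC(C)(C)c1cc2cc(-c3ccc(O)cc3O)c(=O)oc2cc1O | intermediate
22 | 3-[5-({2-[2,4-bis(methoxymethoxy)-5-(2-methylbut-3-en-2-yl)phenyl]-6-(methoxymethoxy)-1-benzofuran-3-yl}methyl)-2,4-dihydroxyphenyl]-7-hydroxy-6-(2-methylbut-3-en-2-yl)-2H-chromen-2-one | C=CC(C)(C)c1cc(-c2oc3cc(OCOC)ccc3c2Cc2cc(-c3cc4cc(C(C)(C)C=C)c(O)cc4oc3=O)c(O)cc2O)c(OCOC)cc1OCOC | intermediate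
23 | 3-[5-({2-[2,4-dihydroxy-5-(2-methylbut-3-en-2-yl)phenyl]-6-hydroxy-1-benzofuran-3-yl}methyl)-2,4-dihydroxyphenyl]-7-hydroxy-6-(2-methylbut-3-en-2-yl)-2H-chromen-2-one | C=CC(C)(C)c1cc(-c2oc3cc(O)ccc3c2Cc2cc(-c3cc4cc(C(C)(C)C=C)c(O)cc4oc3=O)c(O)cc2O)c(O)cc1O | target

**Step count**
Total step count: 16.
Longest linear sequence: 10 steps (1, 2, 3, 4, 6, 7, 8, 9, 15, 16).

**Steps most likely to fail**

Step 15 (Friedel–Crafts union). What may go wrong: the cation may be captured by the electron-rich benzofuran or ring A carbons of a second molecule of 12 (oligomerisation), or by C3', coumarin C8 or a phenolic oxygen of 21. MOM groups may also be lost before the coupling is complete. The fallback replaces the electrophilic substitution by a regiodefined benzylic Suzuki–Miyaura coupling. It sets out from 20 and 12 and comes back to the route at 23. Iodination of 20 with N-iodosuccinimide and catalytic CF3CO2H in MeCN at 0 °C should give 3-[5-iodo-2,4-bis(methoxymethoxy)phenyl]-7-(methoxymethoxy)-6-(2-methylbut-3-en-2-yl)-2H-chromen-2-one F1, since the position between the two MOM ethers is shielded. Miyaura borylation (B2pin2, PdCl2(dppf), KOAc, dioxane, 80 °C) should then give 3-[2,4-bis(methoxymethoxy)-5-(4,4,5,5-tetramethyl-1,3,2-dioxaborolan-2-yl)phenyl]-7-(methoxymethoxy)-6-(2-methylbut-3-en-2-yl)-2H-chromen-2-one F2. Alcohol 12 is converted with methyl chloroformate and pyridine in CH2Cl2 at 0 °C into {2-[2,4-bis(methoxymethoxy)-5-(2-methylbut-3-en-2-yl)phenyl]-6-(methoxymethoxy)-1-benzofuran-3-yl}methyl methyl carbonate F3. Coupling of F2 with F3 through an η3-benzylpalladium intermediate ([Pd(C3H5)Cl]2, 1,5-bis(diphenylphosphino)pentane, K2CO3, DMF/H2O, 80 °C) should give the hexakis(methoxymethyl) ether of the target F4. Acid methanolysis as in step 16 then gives 23.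

Step 2 (γ-selective reverse prenylation; step 13 is the same reaction type). What may go wrong: σ–π–σ isomerisation of the allylpalladium intermediate may erode the branch selectivity and deliver the linear prenyl arene, and oxidative addition para to the phenoxide may be slow enough for protodeboronation to win. The fallback builds the quaternary carbon by enolate arylation and the vinyl group by olefination. It sets out from 2 and comes back at 4. Palladium-catalysed α-arylation of isobutyraldehyde (Pd(OAc)2, rac-BINAP, Cs2CO3, dioxane, 80 °C) should give 2-[5-acetyl-4-hydroxy-2-(methoxymethoxy)phenyl]-2-methylpropanal F5, in which no allyl isomer question arises. Wittig methylenation (Ph3PCH3Br, KN(SiMe3)2, 2.2 equiv of ylide, THF, −78 to 0 °C) then gives 4; the first equivalent of ylide only deprotonates the phenol, and the resulting phenoxide deactivates the acetyl group.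

Step 7 (key direct arylation). What may go wrong: oxidative addition into the electron-rich C–Br bond may be slow and lead to protodebromination, palladation of C3–H may fail, or the arylpalladium species may be diverted into intermolecular Heck reaction with a vinyl group. The fallback swaps the roles of the two partners, with the halogen on coumarin C3 and the C–H bond on the aryl ether. It sets out from 6 and comes back at 10. Tosylate 6 and commercial 3-(methoxymethoxy)phenol (COCOc1cccc(O)c1; K2CO3, DMF, 60 °C) should give 4-[3-(methoxymethoxy)phenoxy]-7-(methoxymethoxy)-6-(2-methylbut-3-en-2-yl)-2H-chromen-2-one F6. N-Iodosuccinimide in MeCN should iodinate the nucleophilic C3 to give 3-iodo-4-[3-(methoxymethoxy)phenoxy]-7-(methoxymethoxy)-6-(2-methylbut-3-en-2-yl)-2H-chromen-2-one F7. Zerovalent palladium (Pd(OAc)2, PPh3, NaOAc, DMA, 110 °C) then inserts into the very reactive C3–I bond and arylates the phenoxy ring at the C–H para to the MOM ether, the other ortho position lying between two oxygens. This known coumestan closure gives 10.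

**Further compounds**
F1 | step 15 | 3-[5-iodo-2,4-bis(methoxymethoxy)phenyl]-7-(methoxymethoxy)-6-(2-methylbut-3-en-2-yl)-2H-chromen-2-one | C=CC(C)(C)c1cc2cc(-c3cc(I)c(OCOC)cc3OCOC)c(=O)oc2cc1OCOC
F2 | step 15 | 3-[2,4-bis(methoxymethoxy)-5-(4,4,5,5-tetramethyl-1,3,2-dioxaborolan-2-yl)phenyl]-7-(methoxymethoxy)-6-(2-methylbut-3-en-2-yl)-2H-chromen-2-one | C=CC(C)(C)c1cc2cc(-c3cc(B4OC(C)(C)C(C)(C)O4)c(OCOC)cc3OCOC)c(=O)oc2cc1OCOC
F3 | step 15 | {2-[2,4-bis(methoxymethoxy)-5-(2-methylbut-3-en-2-yl)phenyl]-6-(methoxymethoxy)-1-benzofuran-3-yl}methyl methyl carbonate | C=CC(C)(C)c1cc(-c2oc3cc(OCOC)ccc3c2COC(=O)OC)c(OCOC)cc1OCOC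
F4 | step 15 | hexakis(methoxymethyl) ether of the target | C=CC(C)(C)c1cc(-c2oc3cc(OCOC)ccc3c2Cc2cc(-c3cc4cc(C(C)(C)C=C)c(OCOC)cc4oc3=O)c(OCOC)cc2OCOC)c(OCOC)cc1OCOC
F5 | step 2 | 2-[5-acetyl-4-hydroxy-2-(methoxymethoxy)phenyl]-2-methylpropanal | CC(=O)c1cc(C(C)(C)C=O)c(OCOC)cc1O
F6 | step 7 | 4-[3-(methoxymethoxy)phenoxy]-7-(methoxymethoxy)-6-(2-methylbut-3-en-2-yl)-2H-chromen-2-one | C=CC(C)(C)c1cc2c(Oc3cccc(OCOC)c3)cc(=O)oc2cc1OCOC
F7 | step 7 | 3-iodo-4-[3-(methoxymethoxy)phenoxy]-7-(methoxymethoxy)-6-(2-methylbut-3-en-2-yl)-2H-chromen-2-one | C=CC(C)(C)c1cc2c(Oc3cccc(OCOC)c3)c(I)c(=O)oc2cc1OCOC
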